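## Retrosynthetic overview

1. The last step is an enantioselective Rh-catalysed 1,4-arylation of an achiral isoflavone–flavone tetraol with a 4-oxyphenylzinc. It forms the C2–aryl bond, turns the chromone into the chromanone and sets C2. C3 follows by equilibration to trans.
2. Both 5-OH groups come from a twofold carbonyl-directed peri C–H hydroxylation of the isoflavone–flavone. The two isopropyl ethers are removed afterwards.
3. The flavone pyranone (second heterocycle) comes from a carbonylative annulation of a bromo-isoflavone, CO and 2-hydroxy-4-methoxyacetophenone.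
4. The isoflavone pyranone (first heterocycle) comes from a 2'-hydroxychalcone by a Tl(III)-induced oxidative 1,2-aryl shift. This shift creates the C3–C3' interflavonoid bond.
5. The chalcone comes from a resorcinol/acetic acid-derived ketone and a 4-bromophenol/formaldehyde-derived aldehyde.

Assumption: the facial sense of Rh/(S)-BINAP is carried over from cyclic enones, 4-quinolones and chromones ((S)-ligand gives the (S)-2-aryl product); if the isoflavone answers in the opposite sense, (R)-BINAP is used instead.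

## Route

Step 1
Reactants: 1 resorcinol; 2 acetic acid
Product: 3 1-(2,4-dihydroxyphenyl)ethan-1-one
Conditions: AcOH, ZnCl2 (1.2 equiv), 145 °C, 30 min; dil. HCl
Reagents that add atoms: none
Why: Nencki (ZnCl2-mediated Friedel–Crafts) C-acylation goes to the unhindered carbon that is para to one OH and ortho to the other, and it stops after one acylation because the chelated ketone deactivates the ring.

Step 2
Reactants: 3 1-(2,4-dihydroxyphenyl)ethan-1-one
Product: 4 1-(2-hydroxy-4-methoxyphenyl)ethan-1-one (paeonol)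
Conditions: MeI (1.05 equiv), K2CO3 (1.1 equiv), acetone, reflux
Reagents that add atoms: iodomethane CI
Why: Williamson etherification is selective because the 2-OH is locked in a hydrogen bond to the ketone, so one equivalent of MeI alkylates only the more acidic 4-OH.

Step 3
Reactants: 3 1-(2,4-dihydroxyphenyl)ethan-1-one
Product: 5 1-(2-hydroxy-4-isopropoxyphenyl)ethan-1-one
Conditions: i-PrBr (1.2 equiv), K2CO3 (1.2 equiv), DMF, 60 °C
Reagents that add atoms: 2-bromopropane CC(C)Br
Why: Williamson etherification shows the same chelation-based 4-O selectivity as in step 2, and the isopropyl ether withstands base, acid, Pd and oxidants yet is cleaved later by BCl3 beside a methyl ether.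

Step 4
Reactants: 6 4-bromophenol; 7 formaldehyde (as paraformaldehyde)
Product: 9 5-bromo-2-hydroxybenzaldehyde, via salicyl alcohol 8 (not isolated)
Conditions: (CH2O)n (6.8 equiv), MgCl2 (1.5 equiv), Et3N (3.8 equiv), MeCN, reflux; 1 M HCl
Reagents that add atoms: none
Why: In the Casnati–Skattebøl ortho-formylation the magnesium phenoxide delivers formaldehyde only to the ortho carbon (para is blocked by Br), and a second formaldehyde oxidises the salicyl alkoxide by hydride transfer.

Step 5
Reactants: 9 5-bromo-2-hydroxybenzaldehyde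
Product: 10 5-bromo-2-isopropoxybenzaldehyde
Conditions: i-PrBr (1.5 equiv), K2CO3 (1.5 equiv), DMF, 70 °C
Reagents that add atoms: 2-bromopropane CC(C)Br
Why: Williamson etherification masks the phenol, which would otherwise be oxidised by Tl(III), and turns it into the ortho-alkoxy donor that drives the later aryl migration.

Step 6
Reactants: 5 1-(2-hydroxy-4-isopropoxyphenyl)ethan-1-one; 10 5-bromo-2-isopropoxybenzaldehyde
Product: 11 (E)-3-(5-bromo-2-isopropoxyphenyl)-1-(2-hydroxy-4-isopropoxyphenyl)prop-2-en-1-one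
Conditions: KOH (3 equiv), EtOH, 23 °C, 24 h; 1 M HCl
Reagents that add atoms: none
Why: Claisen–Schmidt aldol condensation of a methyl ketone and a non-enolisable aldehyde gives the conjugated E-chalcone under thermodynamic control.

Step 7
Reactants: 11 (E)-3-(5-bromo-2-isopropoxyphenyl)-1-(2-hydroxy-4-isopropoxyphenyl)prop-2-en-1-one
Product: 13 3-(5-bromo-2-isopropoxyphenyl)-7-isopropoxy-4H-chromen-4-one, via dimethyl acetal 12 (not isolated)
Conditions: Tl(NO3)3·3H2O (1.1 equiv), MeOH–HC(OMe)3, 23 °C, 12 h; then 3 M HCl, reflux, 2 h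
Reagents that add atoms: methanol CO (its OMe groups stand only in 12 and leave again)
Why: This is the Tl(III)-mediated oxidative 1,2-aryl migration of a chalcone, in which oxythallation puts MeOH on the benzylic carbon and Tl on the α-carbon, loss of Tl(I) is assisted by a phenonium-type shift of the ortho-alkoxyaryl group to the α-carbon (forming the C3–C3' bond), the oxocarbenium ion is trapped as acetal 12, and HCl closes the 2'-OH onto the masked aldehyde with loss of MeOH to give the isoflavone.

Step 8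
Reactants: 13 3-(5-bromo-2-isopropoxyphenyl)-7-isopropoxy-4H-chromen-4-one; 4 1-(2-hydroxy-4-methoxyphenyl)ethan-1-one; 14 carbon monoxide
Product: 17 7-isopropoxy-3-[2-isopropoxy-5-(7-methoxy-4-oxo-4H-chromen-2-yl)phenyl]-4H-chromen-4-one, via aryl ester 15 (not isolated), via 1,3-diketone 16 (not isolated)
Conditions: Pd(OAc)2 (2 mol %), n-BuPAd2 (6 mol %), CO (10 bar), DBU (3 equiv), 4 Å MS, DMF, 115 °C, 20 h
Reagents that add atoms: none
Why: The known Pd-catalysed carbonylative flavone synthesis from aryl bromides and 2-hydroxyacetophenones runs as aryloxycarbonylation, DBU-induced Baker–Venkataraman O-to-C acyl transfer and cyclodehydration in one pot, while 13 carries no free OH that could compete and the sieves take up the water that could open the isoflavone.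

Step 9
Reactants: 17 7-isopropoxy-3-[2-isopropoxy-5-(7-methoxy-4-oxo-4H-chromen-2-yl)phenyl]-4H-chromen-4-one
Product: 19 5-hydroxy-3-[5-(5-hydroxy-7-methoxy-4-oxo-4H-chromen-2-yl)-2-isopropoxyphenyl]-7-isopropoxy-4H-chromen-4-one, via bis(trifluoroacetate) 18 (not isolated)
Conditions: [RuCl2(p-cymene)]2 (10 mol %), PhI(OCOCF3)2 (5 equiv), TFA–TFAA, 80 °C; then aq. NaHCO3–MeOH
Reagents that add atoms: [bis(trifluoroacetoxy)iodo]benzene O=C(OI(OC(=O)C(F)(F)F)c1ccccc1)C(F)(F)F
Why: In this Ru(II)-catalysed carbonyl-directed C–H oxygenation (known for flavones and chromones) each pyranone C=O steers a five-membered ruthenacycle to its peri C5–H, I(III) converts it into an aryl trifluoroacetate that resists over-oxidation and hydrolyses on work-up, and any partial loss of isopropyl groups is harmless because they are removed next.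

Step 10
Reactants: 19 5-hydroxy-3-[5-(5-hydroxy-7-methoxy-4-oxo-4H-chromen-2-yl)-2-isopropoxyphenyl]-7-isopropoxy-4H-chromen-4-one
Product: 20 5,7-dihydroxy-3-[2-hydroxy-5-(5-hydroxy-7-methoxy-4-oxo-4H-chromen-2-yl)phenyl]-4H-chromen-4-one
Conditions: BCl3 (8 equiv), CH2Cl2, −78 → 23 °C; H2O
Reagents that add atoms: none
Why: In this Lewis-acid ether cleavage BCl3 cleaves the secondary isopropyl aryl ethers through SN1-like collapse of the O–BCl3 complex, the non-chelated 7-OMe group is inert to BCl3 at or below room temperature, and no stereocentre is present yet.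

Step 11
Reactants: 6 4-bromophenol
Product: 21 (4-bromophenoxy)trimethylsilane
Conditions: HMDS (0.6 equiv), neat, reflux; distil
Reagents that add atoms: hexamethyldisilazane C[Si](C)(C)N[Si](C)(C)C
Why: O-silylation by HMDS gives ammonia as the only by-product, and the TMS ether survives Grignard formation yet falls off in the final acidic work-up.

Step 12
Reactants: 20 5,7-dihydroxy-3-[2-hydroxy-5-(5-hydroxy-7-methoxy-4-oxo-4H-chromen-2-yl)phenyl]-4H-chromen-4-one; 21 (4-bromophenoxy)trimethylsilane
Product: 27 (2S,3R)-5,7-dihydroxy-3-[2-hydroxy-5-(5-hydroxy-7-methoxy-4-oxo-4H-chromen-2-yl)phenyl]-2-(4-hydroxyphenyl)-2,3-dihydro-4H-chromen-4-one, via tetrakis-TMS ether 22 (not isolated), via arylmagnesium bromide 23 (not isolated), via arylzinc chloride 24 (not isolated), via silyl enol ether 25 (not isolated), via cis ketone 26 (not isolated)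
Conditions: (i) 20, HMDS, cat. TMSCl, THF, reflux, evaporate; (ii) 21 (3 equiv), Mg, THF, then ZnCl2, 0 °C; (iii) [RhCl(C2H4)2]2 (2.5 mol %), (S)-BINAP (5.5 mol %), TMSCl (3 equiv), THF, 20 °C, 24 h; (iv) 1 M HCl, THF–MeOH, 23–40 °C
Reagents that add atoms: hexamethyldisilazane C[Si](C)(C)N[Si](C)(C)C; magnesium [Mg]; zinc chloride Cl[Zn]Cl; chlorotrimethylsilane C[Si](C)(C)Cl (their atoms stand only in 22–25 and none stays in 27)
Why: Proposed new method: Rh(I)/(S)-BINAP-catalysed enantioselective 1,4-addition of an arylzinc chloride to an isoflavone (an α-aryl, trisubstituted chromone acceptor, masked in situ as its per-TMS ether), in which ArZnCl transmetalates to Rh–Cl, the aryl–Rh species binds C2=C3 on the face left open by the ligand and inserts so that the aryl goes to the unsubstituted C2 (this fixes 2S, while the 2-aryl-substituted flavone enone is too hindered to insert), TMSCl polarises the vinylogous ester towards a 4-silyloxybenzopyrylium and traps the oxa-π-allyl rhodium as silyl enol ether 25, which shuts off retro-oxa-Michael racemisation, and the acidic work-up strips all silyl groups and equilibrates the labile C3 centre through the enol from cis 26 to the diequatorial trans (3R) ketone; the closest known reaction type is the Rh/BINAP-catalysed asymmetric 1,4-addition of ArZnCl/TMSCl to 4-quinolones and 2,3-dihydro-4-pyridones and of arylboronic acids to 3-unsubstituted chromones.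

## Compound list

1 | resorcinol | Oc1cccc(O)c1 | starting material
2 | acetic acid | CC(=O)O | starting material
3 | 1-(2,4-dihydroxyphenyl)ethan-1-one | CC(=O)c1ccc(O)cc1O | intermediate
4 | 1-(2-hydroxy-4-methoxyphenyl)ethan-1-one (paeonol) | CC(=O)c1ccc(OC)cc1O | intermediate
5 | 1-(2-hydroxy-4-isopropoxyphenyl)ethan-1-one | CC(=O)c1ccc(OC(C)C)cc1O | intermediate
6 | 4-bromophenol | Oc1ccc(Br)cc1 | starting material
7 | formaldehyde (used as paraformaldehyde, drawn as monomer) | C=O | starting material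
8 | 4-bromo-2-(hydroxymethyl)phenol (present as magnesium salt) | OCc1cc(Br)ccc1O | intermediate
9 | 5-bromo-2-hydroxybenzaldehyde | O=Cc1cc(Br)ccc1O | intermediate
10 | 5-bromo-2-isopropoxybenzaldehyde | O=Cc1cc(Br)ccc1OC(C)C | intermediate
11 | (E)-3-(5-bromo-2-isopropoxyphenyl)-1-(2-hydroxy-4-isopropoxyphenyl)prop-2-en-1-one | CC(C)Oc1ccc(C(=O)/C=C/c2cc(Br)ccc2OC(C)C)c(O)c1 | intermediate
12 | 2-(5-bromo-2-isopropoxyphenyl)-1-(2-hydroxy-4-isopropoxyphenyl)-3,3-dimethoxypropan-1-one (racemic) | CC(C)Oc1ccc(C(=O)C(C(OC)OC)c2cc(Br)ccc2OC(C)C)c(O)c1 | intermediate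
13 | 3-(5-bromo-2-isopropoxyphenyl)-7-isopropoxy-4H-chromen-4-one | CC(C)Oc1ccc2c(=O)c(-c3cc(Br)ccc3OC(C)C)coc2c1 | intermediate
14 | carbon monoxide | [C-]#[O+] | starting material
15 | 2-acetyl-5-methoxyphenyl 4-isopropoxy-3-(7-isopropoxy-4-oxo-4H-chromen-3-yl)benzoate | CC(=O)c1ccc(OC)cc1OC(=O)c1ccc(OC(C)C)c(-c2coc3cc(OC(C)C)ccc3c2=O)c1 | intermediate
16 | 1-(2-hydroxy-4-methoxyphenyl)-3-[4-isopropoxy-3-(7-isopropoxy-4-oxo-4H-chromen-3-yl)phenyl]propane-1,3-dione | COc1ccc(C(=O)CC(=O)c2ccc(OC(C)C)c(-c3coc4cc(OC(C)C)ccc4c3=O)c2)c(O)c1 | intermediate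
17 | 7-isopropoxy-3-[2-isopropoxy-5-(7-methoxy-4-oxo-4H-chromen-2-yl)phenyl]-4H-chromen-4-one | COc1ccc2c(=O)cc(-c3ccc(OC(C)C)c(-c4coc5cc(OC(C)C)ccc5c4=O)c3)oc2c1 | intermediate
18 | 5,5''-bis(trifluoroacetate) of 19 | COc1cc(OC(=O)C(F)(F)F)c2c(=O)cc(-c3ccc(OC(C)C)c(-c4coc5cc(OC(C)C)cc(OC(=O)C(F)(F)F)c5c4=O)c3)oc2c1 | intermediate
19 | 5-hydroxy-3-[5-(5-hydroxy-7-methoxy-4-oxo-4H-chromen-2-yl)-2-isopropoxyphenyl]-7-isopropoxy-4H-chromen-4-one | COc1cc(O)c2c(=O)cc(-c3ccc(OC(C)C)c(-c4coc5cc(OC(C)C)cc(O)c5c4=O)c3)oc2c1 | intermediate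
20 | 5,7-dihydroxy-3-[2-hydroxy-5-(5-hydroxy-7-methoxy-4-oxo-4H-chromen-2-yl)phenyl]-4H-chromen-4-one | COc1cc(O)c2c(=O)cc(-c3ccc(O)c(-c4coc5cc(O)cc(O)c5c4=O)c3)oc2c1 | intermediate
21 | (4-bromophenoxy)trimethylsilane | C[Si](C)(C)Oc1ccc(Br)cc1 | intermediate
22 | tetrakis(trimethylsilyl) ether of 20 | COc1cc(O[Si](C)(C)C)c2c(=O)cc(-c3ccc(O[Si](C)(C)C)c(-c4coc5cc(O[Si](C)(C)C)cc(O[Si](C)(C)C)c5c4=O)c3)oc2c1 | intermediate
23 | [4-(trimethylsilyloxy)phenyl]magnesium bromide | C[Si](C)(C)Oc1ccc([Mg]Br)cc1 | intermediate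
24 | [4-(trimethylsilyloxy)phenyl]zinc chloride | C[Si](C)(C)Oc1ccc([Zn]Cl)cc1 | intermediate
25 | hexa-TMS 2,3-diaryl-4-silyloxy-2H-chromene; C2 is (R) by CIP, with the same spatial arrangement as 2S in 27 (the priorities change) | COc1cc(O[Si](C)(C)C)c2c(=O)cc(-c3ccc(O[Si](C)(C)C)c(C4=C(O[Si](C)(C)C)c5c(O[Si](C)(C)C)cc(O[Si](C)(C)C)cc5O[C@@H]4c4ccc(O[Si](C)(C)C)cc4)c3)oc2c1 | intermediate
26 | (2S,3S)-cis epimer of 27 | COc1cc(O)c2c(=O)cc(-c3ccc(O)c([C@@H]4C(=O)c5c(O)cc(O)cc5O[C@@H]4c4ccc(O)cc4)c3)oc2c1 | intermediate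
27 | (2S,3R)-5,7-dihydroxy-3-[2-hydroxy-5-(5-hydroxy-7-methoxy-4-oxo-4H-chromen-2-yl)phenyl]-2-(4-hydroxyphenyl)-2,3-dihydro-4H-chromen-4-one (2,3-trans) | COc1cc(O)c2c(=O)cc(-c3ccc(O)c([C@H]4C(=O)c5c(O)cc(O)cc5O[C@@H]4c4ccc(O)cc4)c3)oc2c1 | target

## Step count and risks

Total step count: 12.
Longest linear sequence: 8 (steps 1, 3, 6, 7, 8, 9, 10, 12; the branch through steps 4 and 5 has the same length).

**Step 12 (the new reaction).** Insertion of aryl–Rh into a trisubstituted, α-arylated and electron-rich acceptor may be too slow. An uncatalysed arylation of the TMSCl-activated chromone may also erode the ee.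

The fallback uses known chemistry. It sets out from 20 and 21 and comes back at 27.
- 20 is persilylated to 22 as before.
- 22 is treated with Grignard reagent 23, CuBr·SMe2 and TMSCl in THF at −40 °C. This is the TMSCl-accelerated aryl-copper conjugate addition established for chromones.
- The addition gives 25 together with the enantiomeric silyl enol ether F1.
- The same HCl work-up passes through 26 and the (2R,3R)-cis ketone F2. It ends at the racemic trans ketone, that is 27 and the (2R,3S)-trans ketone F3.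
- The two enantiomers are separated by preparative SFC on an amylose-type chiral phase.

**Step 9.** The twofold oxygenation of a large substrate in hot TFA with I(III) may stop at the mono stage or oxidise the alkoxyarenes.

The fallback sets out from 17 and comes back at 19.
- It uses carbonyl-directed Ir-catalysed ortho C–H borylation ([Ir(OMe)(cod)]2, AsPh3, B2pin2, octane, 120 °C).
- This gives the 5,5''-bis(pinacolboronate) F4 under neutral, non-oxidising conditions.
- NaBO3·4H2O in THF–H2O at 23 °C then converts both C–B bonds into the phenols of 19.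

**Step 8.** DBU at 115 °C, together with the water released in the cyclodehydration, may open the base-sensitive isoflavone.

The fallback sets out from 13 and comes back at 17. It avoids strong base altogether.
- Pd-catalysed reductive formylation of 13 (Pd(OAc)2, n-BuPAd2, 14/H2, TMEDA, toluene, 100 °C) gives 4-isopropoxy-3-(7-isopropoxy-4-oxo-4H-chromen-3-yl)benzaldehyde F5.
- Acid-promoted Claisen–Schmidt condensation with 4 (BF3·OEt2, dioxane, 23 °C) gives the 2'-hydroxychalcone F6.
- Oxidative cyclisation with catalytic I2 in DMSO at 130 °C closes the flavone ring to 17.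

## Further compounds

F1 | step 12 | (2S)-enantiomer of silyl enol ether 25 | COc1cc(O[Si](C)(C)C)c2c(=O)cc(-c3ccc(O[Si](C)(C)C)c(C4=C(O[Si](C)(C)C)c5c(O[Si](C)(C)C)cc(O[Si](C)(C)C)cc5O[C@H]4c4ccc(O[Si](C)(C)C)cc4)c3)oc2c1
F2 | step 12 | (2R,3R)-cis ketone (enantiomer of 26) | COc1cc(O)c2c(=O)cc(-c3ccc(O)c([C@H]4C(=O)c5c(O)cc(O)cc5O[C@H]4c4ccc(O)cc4)c3)oc2c1
F3 | step 12 | (2R,3S)-trans ketone (enantiomer of 27) | COc1cc(O)c2c(=O)cc(-c3ccc(O)c([C@@H]4C(=O)c5c(O)cc(O)cc5O[C@H]4c4ccc(O)cc4)c3)oc2c1
F4 | step 9 | 5,5''-bis(pinacolboronate) of 17 | COc1cc(B2OC(C)(C)C(C)(C)O2)c2c(=O)cc(-c3ccc(OC(C)C)c(-c4coc5cc(OC(C)C)cc(B6OC(C)(C)C(C)(C)O6)c5c4=O)c3)oc2c1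
F5 | step 8 | 4-isopropoxy-3-(7-isopropoxy-4-oxo-4H-chromen-3-yl)benzaldehyde | O=Cc1ccc(OC(C)C)c(-c2coc3cc(OC(C)C)ccc3c2=O)c1
F6 | step 8 | (E)-1-(2-hydroxy-4-methoxyphenyl)-3-[4-isopropoxy-3-(7-isopropoxy-4-oxo-4H-chromen-3-yl)phenyl]prop-2-en-1-one | COc1ccc(C(=O)/C=C/c2ccc(OC(C)C)c(-c3coc4cc(OC(C)C)ccc4c3=O)c2)c(O)c1
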